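| flask | Q | L | time |
|---|---|---|---|
| epsilon | 0.500 M | 0.600 M |  |
| delta | 0.200 M | 0.300 M |  |
| theta | 0.500 M | 1.20 M |  |
| alpha | 1.50 M | 0.600 M |  |
| eta | 1.50 M | 1.80 M | 23 min |

- epsilon run (time / min: [J] / M): 3.3: 0.071; 6.6: 0.157; 9.9: 0.205; 13: 0.239; 16: 0.258; 20: 0.270; 23: 0.268
- delta run (time / min: [J] / M): 3.3: 0.021; 6.6: 0.042; 9.9: 0.062; 13: 0.078; 16: 0.077; 20: 0.076; 23: 0.088
- theta run (time / min: [J] / M): 3.3: 0.096; 6.6: 0.213; 9.9: 0.280; 13: 0.312; 16: 0.331; 20: 0.343; 23: 0.351
- alpha run (time / min: [J] / M): 3.3: 0.193; 6.6: 0.382; 9.9: 0.465; 13: 0.497; 16: 0.510; 20: 0.519; 23: 0.520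

(scatter of a reading: 0.003 M)

- Overall: Q + L -> J.
- Constant volume, constant temperature.
- The analysis sees a species whether free or bound.
- "The second partner" is L.
- An order is taken over about fifteen percent of the charge, up and down.

1. apparent order in [Q] of the starting rate, round the charge of the epsilon run (the rate where two percent of its Q have turned into J) (one fixed amount of J, the same in the runs compared)
2. apparent order in [L] of the starting rate, round the charge of the epsilon run (the rate where two percent of its Q have turned into J)
3. J in the eta run at 23 min, as a share of the Q charged

These flasks are slow on a scale of minutes, and the slowness has a shape: J climbs, then slows, and at the last reading it stands short of the Q charged. At 23 min J stands at 53.6% of Q in epsilon, 70.2% in theta and 34.7% in alpha.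

We read this as a race. Each Q that leaves ends either in J or in a loss, with odds for J of L against a constant level B. As L falls, the Q not in J sums to B times ln(charged L over L left), where L left is the charge less the J made. Dividing that Q by that logarithm gives B as 0.392 M in epsilon, 0.431 M in theta and 0.486 M in alpha. These are readings at the asked time, so any Q still unturned is counted in them. Their mean, 0.436 M, is our break-even L: the level at which a leaving Q is as likely to be lost as to become J.

By its charge, Q is the limiting reagent in eta, with less charged than L. We take two extreme versions. If L stayed at its charge, the share of Q in J would be L/(L + B) = 80.5%, a J of 1.21 M. If L dropped at once to the 0.593 M that this J leaves, the share would be 57.6%. In our race L runs from the first level towards the second, so the share we reckon for eta lies between them.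

A trial J midway, 1.04 M, leaves L at 0.764 M, and the race rule then returns 1.13 M, more than the trial. We commit to the middle of these two, 72.1% of Q, and we reckon no orders.

The forecast, holding that the “plateaus look like an approach to equilibrium”, gives orders of 0.87 in Q and 0.47 in L, and 71% for eta, less than our share.

The eta flask gives 71.5%, 0.6 percentage points less than our share, with orders of 0.61 in Q and 0.39 in L.

    Q → G (0.2442 min⁻¹)
    G + L → J (0.5646 M⁻¹ min⁻¹)
    G → X (0.1104 min⁻¹)
    2 L ⇌ L2, settled at all times (0.9570 M⁻¹)
    L → Zu (0.03132 min⁻¹)

With twice the L of epsilon, theta runs 1.3 times as fast at the same amount of J. With 1.07 M of J in eta, the same division gives a break-even L of 0.473 M, against the 0.436 M we carried.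

The runs were computed for substances that don't exist.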